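## The problem

The target is a depsidone. Two benzene rings (ring A and ring B) are joined twice, through a diaryl ether oxygen and through an ester, so that a seven-membered dioxepinone (ring C) lies between them. Ring B is also fused to a 2,2-dimethylchroman-4-one. There is no stereocentre, so every difficulty is one of regiochemistry and functional-group tolerance.

Ring A carries, on six consecutive carbons, methyl, hydrogen, hydroxyl, formyl, the ether oxygen and the lactone carbonyl. Ring B is fully substituted: ester oxygen, methyl, ketone carbon, pyranone oxygen, free hydroxyl and ether oxygen. The ether oxygen therefore has two ortho substituents on each ring, which makes a late intermolecular aryl ether coupling the least attractive bond to form.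

On ring B the ether oxygen is flanked by two oxygens, the lactone oxygen and the free hydroxyl. Only one of them may close ring C, so they must stay distinguishable until the lactone exists.

The groups that will not survive rough treatment are the aryl ester of ring C (opened by alkoxide, hydroxide or thiolate), the ortho-hydroxy aldehyde (reduction, organometallics), the chromanone (a β-aryloxy ketone, enolisable and open to retro-oxa-Michael cleavage) and the electron-rich phenols.

The feature that opens the key step is on ring A. The formyl-bearing carbon and the aryloxy-bearing carbon are neighbours and can both come from an alkyne, a 3-aryloxypropynal. The other four ring carbons (carboxyl-bearing, methyl-bearing, CH, hydroxyl-bearing) map onto the silyl dienolate of a 3-methylglutaconate diester.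

## Retrosynthesis

Ring B positions are numbered as in the chromanone (O1, C2, C3, C4 ketone, C5 methyl, C6, C7, C8).

**Free C8 hydroxyl.** Target 22 is traced back to its C8 methyl ether 21; only an O–CH3 bond is cut. The methyl group is what tells the C8 oxygen from the C6 oxygen while ring C is closed, and it comes with the starting quinone. The forward step has to cleave one aryl methyl ether in the presence of the aryl ester, the aldehyde and the chromanone.

**Ring C.** In 21 the ester C–O bond between the ring A carbonyl and the C6 oxygen is cut, giving hydroxy acid 20. The neighbouring cut, the diaryl ether, is rejected here: that bond is ortho-substituted on both sides, whereas the ester is the weaker bond and forms by simple dehydration once the two rings are held together by the ether. The forward reaction is a seven-membered lactonization. Its regiochemistry is not in question, because the only other oxygen ortho to the ether is methylated.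

**Unmasking.** Hydroxy acid 20 comes from benzyl ether acid 19 and that from methyl ester 18. Benzyl on the C6 oxygen is chosen because it can be removed at low temperature without touching the C8 methyl ether or the aldehyde. The methyl ester is simply what the diene delivers. The forward steps must free a di-ortho-substituted benzoate without hydroxide.

**Ring A (key disconnection).** In 18 two C–C bonds of ring A are cut: carboxyl-bearing carbon to aryloxy-bearing carbon, and formyl-bearing carbon to hydroxyl-bearing carbon. This gives aryloxypropynal 13 and vinylketene silyl acetal 15.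
- Against cutting the aryl ether C–O bond, this cut makes the crowded ether an ordinary O–C(sp) bond on a phenol, and takes ring A back to a commercial acyclic diester.
- The formyl group is both the activating group of the dienophile and a substituent of the target, so no carbon is added or removed afterwards.
- The forward reaction has to pair the ester-bearing terminus of the diene with the alkyne carbon β to the aldehyde, and has to aromatise by loss of methanol.

**Ynol ether.** Ynal 13 is taken back through propargylic alcohol 12 and its silyl ether 11 to phenol 7 and gem-dibromoalkene 9. The bond cut is O–C(sp). The aldehyde is carried as a silyl-protected primary alcohol rather than as an acetal, because unmasking an acetal next to an ynol ether would need acid and invite hydration or Meyer–Schuster rearrangement. The forward coupling must tolerate the ketone, which rules out routes through alkyllithium reagents as first choice.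

**Oxygen pattern of ring B.** Phenol 7 comes from benzyl ether 6 by cleavage of the C7 O–CH3 bond, and 6 from phenol 5 by benzylation. The C7 methoxy group is the only one para to the ketone, so a nucleophile should pick it out. Benzylation comes first because 5 has a single free hydroxyl, exactly the one that must later carry the ester.

**Chromanone.** Chromanone 5 is cut at the aryl–acyl bond and at O1–C2, giving hydroquinone 2 and 3-methylbut-2-enoic acid 3. Hydroquinone 2 has one free ring position, and only one of its hydroxyls is ortho to it, so acylation and ring closure can take one course only. Hydroquinone 2 is the reduction product of quinone 1, which already holds the methyl group and all four oxygens of ring B.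

**Small fragments.** Diene 15 is the O-silylated anion of dimethyl 3-methylglutaconate 14. Dibromoalkene 9 is the dibromo-olefination product of silyloxyacetaldehyde 8.

## Roads not taken

**Alternative 1: Baeyer–Villiger expansion of a xanthone.** The cut is the ester O–C(ring B) bond, the lactone carbonyl being taken back to a ketone that bridges both rings. Xanthone A1 would be treated with CF3CO3H to give depsidone A2, in which a bromide stands for the formyl group.
- Merits: a xanthone is a robust, flat intermediate made by established acylation and cyclisation chemistry. Ring C arises by ring expansion, not by closing a medium ring. The position of the ester oxygen is fixed by the ketone, so the two ring B oxygens need not be told apart.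
- Weak points: the xanthone carbonyl is a doubly vinylogous ester and adds peracid reluctantly. The ring B carbon must migrate in preference to the ring A carbon, although both are ortho-oxygenated and ortho-methylated. Electron-rich rings are open to peracid oxidation. A2 still lacks the chromanone ring and the formyl group: the bromide would have to be turned into an aldehyde next to an aryl ester, and a pyranone annulated onto a depsidone.
- Comparison: this road is better in avoiding both a hindered ether synthesis and the differentiation of two oxygens. Against that, the chosen plan has the formyl group in place from the key step, builds the chromanone first on a simple hydroquinone, and leaves only deprotection and one lactonization after the key step.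

**Alternative 2: ester-tethered SNAr.** The cut is the ring A C–O ether bond, made last and intramolecularly. Depside A3, with a free ring B phenol and a ring A fluoride, would close with Cs2CO3 to the bis-benzyl ether A4 of the target.
- Merits: the ester is made first by ordinary acylation. The substitution is intramolecular and the fluoride is activated by an ortho formyl and an ortho ester carbonyl. A4 is one debenzylation from the target, the shortest end game of all four plans.
- Weak points: the fully substituted ring A fluoro acid needs its own multi-step arene synthesis. Ring B must offer a free C7 hydroxyl beside a C6 aryl ester, and under carbonate the acyl group can move to the neighbouring phenoxide before substitution, which would give the isomeric ring fusion. The final double debenzylation has to spare the aldehyde.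
- Comparison: in precedent for the ring-closing event and in the number of steps after it, this road is at least as good as the chosen one. The chosen plan sets against it that ring A needs no separate synthesis, being made in one step from a commercial diester, and that the ether oxygen is attached to ring B before any ester exists, so acyl migration cannot scramble the regiochemistry.

**Alternative 3: ring B by Moore rearrangement.** The cut is a C–C bond of ring B. Heating 4-hydroxy-4-propenylcyclobutenone A5 would open it to a dienylketene, whose 6π closure gives diaryl ether A6 with ring B as a hydroquinone.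
- Merits: the crowded oxygen pattern of ring B comes regiospecifically from a squarate. The ether bond is made by addition–elimination on the squarate, not by aryl substitution. The key step is thermal and neutral.
- Weak points: the propenyl metal must add to one of two carbonyls of an aryloxy(methoxy)cyclobutenedione without displacing the aryloxide. Ring A must still be made separately as a pentasubstituted phenol with a protected aldehyde. A6 has two free hydroxyls and an open ring position, so the chromanone must still be annulated under acid, in the presence of a dioxolane and an ester, and the correct hydroxyl lactonised.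
- Comparison: this road is better at delivering the ring B oxygenation without a selective demethylation. The chosen plan obtains ring B from an inexpensive quinone in four steps and spends its ring construction on ring A, where it also installs the formyl group.

Key step: step 10

Assumption: 14 and 15 are drawn as single geometric isomers; the route should not depend on this geometry, since either isomer of 14 gives the same delocalised anion and the acetal carbon of 15 becomes an aromatic carbon.

## Steps

Step 1
Reactants: 1 2,3-dimethoxy-5-methyl-1,4-benzoquinone
Product: 2 2,3-dimethoxy-5-methylbenzene-1,4-diol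
Conditions: Na2S2O4, Et2O/H2O, rt
Reagents that add atoms: none
Why: Dithionite reduction of a quinone to its hydroquinone; the product is used directly under argon to avoid reoxidation.

Step 2
Reactants: 2 2,3-dimethoxy-5-methylbenzene-1,4-diol; 3 3-methylbut-2-enoic acid
Product: 5 6-hydroxy-7,8-dimethoxy-2,2,5-trimethylchroman-4-one, via ortho-hydroxyaryl enone 4 (not isolated)
Conditions: MeSO3H/P2O5, 70 °C, Ar
Reagents that add atoms: none
Why: Friedel–Crafts acylation at the only free ring position gives enone 4, and the one hydroxyl ortho to the new acyl group closes the pyranone by 6-endo oxa-Michael addition; this is the known chromanone synthesis from phenols and 3-methylbut-2-enoic acid in MeSO3H/P2O5.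

Step 3
Reactants: 5 6-hydroxy-7,8-dimethoxy-2,2,5-trimethylchroman-4-one
Product: 6 6-(benzyloxy)-7,8-dimethoxy-2,2,5-trimethylchroman-4-one
Conditions: BnBr, K2CO3, DMF, 60 °C
Reagents that add atoms: benzyl bromide, BrCc1ccccc1
Why: Williamson etherification of the single free phenol; carbonate is too weak a base to alkylate at C3.

Step 4
Reactants: 6 6-(benzyloxy)-7,8-dimethoxy-2,2,5-trimethylchroman-4-one
Product: 7 6-(benzyloxy)-7-hydroxy-8-methoxy-2,2,5-trimethylchroman-4-one
Conditions: NaSEt, DMF, 100 °C; then aq. HCl
Reagents that add atoms: none
Why: SN2 demethylation by thiolate; the C7 methoxy group is para to the ketone, so its phenoxide is the best leaving group, and it is twisted out of plane by two ortho oxygens, whereas the C8 methoxy and the benzyl ether sit on unactivated oxygens and should react more slowly.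

Step 5
Reactants: 8 (tert-butyldimethylsilyloxy)acetaldehyde
Product: 9 tert-butyl[(3,3-dibromoprop-2-en-1-yl)oxy]dimethylsilane
Conditions: CBr4, PPh3, Et3N, CH2Cl2, 0 °C
Reagents that add atoms: carbon tetrabromide, BrC(Br)(Br)Br
Why: Ramirez dibromo-olefination (first stage of the Corey–Fuchs sequence); Et3N buffers traces of HBr so that the silyl ether survives.

Step 6
Reactants: 7 6-(benzyloxy)-7-hydroxy-8-methoxy-2,2,5-trimethylchroman-4-one; 9 tert-butyl[(3,3-dibromoprop-2-en-1-yl)oxy]dimethylsilane
Product: 11 6-(benzyloxy)-7-{[3-(tert-butyldimethylsilyloxy)prop-1-yn-1-yl]oxy}-8-methoxy-2,2,5-trimethylchroman-4-one, via bromoenol ether 10 (not isolated)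
Conditions: CuI (cat.), 2,2'-bipyridine, K3PO4, toluene, 110 °C; then t-BuOK, 1,4-dioxane, rt
Reagents that add atoms: none
Why: Copper-catalysed Ullmann-type coupling of a phenol with a gem-dibromoalkene replaces the bromide trans to the CH2OSi group and gives the (Z)-bromoenol ether 10, in which H and Br are anti; t-BuOK then effects E2 dehydrobromination to the ynol ether. No organolithium reagent is involved, so the ketone is tolerated.

Step 7
Reactants: 11 6-(benzyloxy)-7-{[3-(tert-butyldimethylsilyloxy)prop-1-yn-1-yl]oxy}-8-methoxy-2,2,5-trimethylchroman-4-one
Product: 12 6-(benzyloxy)-7-[(3-hydroxyprop-1-yn-1-yl)oxy]-8-methoxy-2,2,5-trimethylchroman-4-one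
Conditions: TBAF, THF, 0 °C; aq. NH4Cl work-up
Reagents that add atoms: none
Why: Fluoride cleavage of the Si–O bond; the non-acidic conditions avoid acid-catalysed Meyer–Schuster rearrangement of the aryloxypropargyl alcohol.

Step 8
Reactants: 12 6-(benzyloxy)-7-[(3-hydroxyprop-1-yn-1-yl)oxy]-8-methoxy-2,2,5-trimethylchroman-4-one
Product: 13 3-{[6-(benzyloxy)-8-methoxy-2,2,5-trimethyl-4-oxochroman-7-yl]oxy}prop-2-ynal
Conditions: MnO2, CH2Cl2, rt
Reagents that add atoms: none
Why: MnO2 oxidation of a propargylic alcohol under neutral heterogeneous conditions; filtration alone should give the ynal, which is taken on without chromatography.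

Step 9
Reactants: 14 dimethyl (E)-3-methylpent-2-enedioate (dimethyl 3-methylglutaconate)
Product: 15 methyl (2E,4Z)-5-methoxy-3-methyl-5-(trimethylsilyloxy)penta-2,4-dienoate
Conditions: LiN(iPr)2, THF, −78 °C; then Me3SiCl
Reagents that add atoms: chlorotrimethylsilane, C[Si](C)(C)Cl
Why: Deprotonation of the doubly activated methylene gives the delocalised glutaconate anion, which is O-silylated to the vinylketene silyl acetal (silyl dienolate formation).

Step 10
Reactants: 13 3-{[6-(benzyloxy)-8-methoxy-2,2,5-trimethyl-4-oxochroman-7-yl]oxy}prop-2-ynal; 15 methyl (2E,4Z)-5-methoxy-3-methyl-5-(trimethylsilyloxy)penta-2,4-dienoate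
Product: 18 methyl 2-{[6-(benzyloxy)-8-methoxy-2,2,5-trimethyl-4-oxochroman-7-yl]oxy}-3-formyl-4-hydroxy-6-methylbenzoate, via cycloadduct ketal 16 (not isolated), via aryl silyl ether 17 (not isolated)
Conditions: 15 (3 equiv), toluene, 80 °C; then 1 M HCl, THF, rt
Reagents that add atoms: none
Why: The electron-rich diene 15 adds across the formyl-activated alkyne of 13 in a normal-demand (4+2) cycloaddition: its ester-bearing terminus, the nucleophilic γ-carbon of the dienolate, bonds to the alkyne carbon β to the aldehyde (the aryloxy carbon), and the acetal carbon bonds to the formyl-bearing carbon. The closest known reaction type is the Diels–Alder/aromatization of 1-alkoxy-1-silyloxydienes with acetylenic aldehydes, ketones and esters to give salicyl derivatives. Ring A is closed by this intermolecular cycloaddition; if the addition is stepwise, the second bond forms by six-membered closure of the allenolate carbon onto the silyloxycarbenium carbon. Cyclohexa-1,4-diene 16 then loses methanol across the ring to give aryl silyl ether 17, and acid work-up frees the phenol. The two sp3 centres of 16 are erased on aromatization, so no stereochemical control is needed. The step needs regioselectivity, secured by the matched push–pull polarization of both partners. It also needs chemoselectivity for the alkyne over the aldehyde C=O, for which no Lewis acid is used, since Lewis acids favour aldol and hetero-Diels–Alder pathways. The benzyl ether on the neighbouring C6 oxygen prevents that oxygen from adding to the activated alkyne.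

Step 11
Reactants: 18 methyl 2-{[6-(benzyloxy)-8-methoxy-2,2,5-trimethyl-4-oxochroman-7-yl]oxy}-3-formyl-4-hydroxy-6-methylbenzoate
Product: 19 2-{[6-(benzyloxy)-8-methoxy-2,2,5-trimethyl-4-oxochroman-7-yl]oxy}-3-formyl-4-hydroxy-6-methylbenzoic acid
Conditions: LiI, pyridine, reflux; then aq. HCl
Reagents that add atoms: none
Why: SN2 attack of iodide at the ester methyl carbon, the standard answer to a di-ortho-substituted benzoate that resists saponification; the methyl iodide is trapped by the solvent, aryl methyl and benzyl ethers are not cleaved, and no hydroxide meets the aldehyde or the chromanone.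

Step 12
Reactants: 19 2-{[6-(benzyloxy)-8-methoxy-2,2,5-trimethyl-4-oxochroman-7-yl]oxy}-3-formyl-4-hydroxy-6-methylbenzoic acid
Product: 20 3-formyl-4-hydroxy-2-[(6-hydroxy-8-methoxy-2,2,5-trimethyl-4-oxochroman-7-yl)oxy]-6-methylbenzoic acid
Conditions: BCl3, C6HMe5, CH2Cl2, −78 °C
Reagents that add atoms: none
Why: Lewis-acid debenzylation with pentamethylbenzene as the benzyl cation trap; at −78 °C the aryl methyl ether, the aldehyde and the ketone should be left alone, which is why it is preferred to hydrogenolysis.

Step 13
Reactants: 20 3-formyl-4-hydroxy-2-[(6-hydroxy-8-methoxy-2,2,5-trimethyl-4-oxochroman-7-yl)oxy]-6-methylbenzoic acid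
Product: 21 ring B methyl ether of the target (lactone of 20 between the carboxyl group and the C6 hydroxyl of ring B)
Conditions: DCC, CH2Cl2/THF, rt
Reagents that add atoms: none
Why: Carbodiimide lactonization closes ring C by 7-exo-trig attack of the ring B hydroxyl on the O-acylisourea, as in established depsidone syntheses; the other oxygen ortho to the ether is still methylated and the ring A hydroxyl cannot reach the carboxyl, so only one lactone can form.

Step 14
Reactants: 21 ring B methyl ether of the target
Product: 22 target depsidone CNP0271978.0
Conditions: BBr3, CH2Cl2, −78 to 0 °C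
Reagents that add atoms: none
Why: BBr3 cleavage of an aryl methyl ether; a methoxy group flanked by two oxygens is cleaved at low temperature, at which the aryl ester, the chelated ortho-hydroxy aldehyde and the chromanone should persist.

## Compound list

1 | 2,3-dimethoxy-5-methyl-1,4-benzoquinone | COC1=C(OC)C(=O)C(C)=CC1=O | starting material
2 | 2,3-dimethoxy-5-methylbenzene-1,4-diol | COc1c(O)cc(C)c(O)c1OC | intermediate
3 | 3-methylbut-2-enoic acid | CC(C)=CC(=O)O | starting material
4 | 1-(2,5-dihydroxy-3,4-dimethoxy-6-methylphenyl)-3-methylbut-2-en-1-one | CC(C)=CC(=O)c1c(C)c(O)c(OC)c(OC)c1O | intermediate (not isolated)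
5 | 6-hydroxy-7,8-dimethoxy-2,2,5-trimethylchroman-4-one | CC1(C)CC(=O)c2c(C)c(O)c(OC)c(OC)c2O1 | intermediate
6 | 6-(benzyloxy)-7,8-dimethoxy-2,2,5-trimethylchroman-4-one | CC1(C)CC(=O)c2c(C)c(OCc3ccccc3)c(OC)c(OC)c2O1 | intermediate
7 | 6-(benzyloxy)-7-hydroxy-8-methoxy-2,2,5-trimethylchroman-4-one | CC1(C)CC(=O)c2c(C)c(OCc3ccccc3)c(O)c(OC)c2O1 | intermediate
8 | (tert-butyldimethylsilyloxy)acetaldehyde | CC(C)(C)[Si](C)(C)OCC=O | starting material
9 | tert-butyl[(3,3-dibromoprop-2-en-1-yl)oxy]dimethylsilane | CC(C)(C)[Si](C)(C)OCC=C(Br)Br | intermediate
10 | (Z)-6-(benzyloxy)-7-{[1-bromo-3-(tert-butyldimethylsilyloxy)prop-1-en-1-yl]oxy}-8-methoxy-2,2,5-trimethylchroman-4-one | CC1(C)CC(=O)c2c(C)c(OCc3ccccc3)c(O/C(Br)=C/CO[Si](C)(C)C(C)(C)C)c(OC)c2O1 | intermediate (not isolated)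
11 | 6-(benzyloxy)-7-{[3-(tert-butyldimethylsilyloxy)prop-1-yn-1-yl]oxy}-8-methoxy-2,2,5-trimethylchroman-4-one | CC1(C)CC(=O)c2c(C)c(OCc3ccccc3)c(OC#CCO[Si](C)(C)C(C)(C)C)c(OC)c2O1 | intermediate
12 | 6-(benzyloxy)-7-[(3-hydroxyprop-1-yn-1-yl)oxy]-8-methoxy-2,2,5-trimethylchroman-4-one | CC1(C)CC(=O)c2c(C)c(OCc3ccccc3)c(OC#CCO)c(OC)c2O1 | intermediate
13 | 3-{[6-(benzyloxy)-8-methoxy-2,2,5-trimethyl-4-oxochroman-7-yl]oxy}prop-2-ynal | CC1(C)CC(=O)c2c(C)c(OCc3ccccc3)c(OC#CC=O)c(OC)c2O1 | intermediate
14 | dimethyl (E)-3-methylpent-2-enedioate | COC(=O)/C=C(\C)CC(=O)OC | starting material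
15 | methyl (2E,4Z)-5-methoxy-3-methyl-5-(trimethylsilyloxy)penta-2,4-dienoate | COC(=O)/C=C(C)/C=C(/OC)O[Si](C)(C)C | intermediate
16 | methyl 2-{[6-(benzyloxy)-8-methoxy-2,2,5-trimethyl-4-oxochroman-7-yl]oxy}-3-formyl-4-methoxy-6-methyl-4-(trimethylsilyloxy)cyclohexa-2,5-diene-1-carboxylate (mixture of stereoisomers at the two sp3 ring carbons, both erased on aromatization) | COC(=O)C1C(C)=CC(OC)(O[Si](C)(C)C)C(C=O)=C1Oc1c(OCc2ccccc2)c(C)c2c(c1OC)OC(C)(C)CC2=O | intermediate (not isolated)
17 | methyl 2-{[6-(benzyloxy)-8-methoxy-2,2,5-trimethyl-4-oxochroman-7-yl]oxy}-3-formyl-6-methyl-4-(trimethylsilyloxy)benzoate | Cc1cc(O[Si](C)(C)C)c(C=O)c(Oc2c(OCc3ccccc3)c(C)c3c(c2OC)OC(C)(C)CC3=O)c1C(=O)OC | intermediate (not isolated)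
18 | methyl 2-{[6-(benzyloxy)-8-methoxy-2,2,5-trimethyl-4-oxochroman-7-yl]oxy}-3-formyl-4-hydroxy-6-methylbenzoate | Cc1cc(O)c(C=O)c(Oc2c(OCc3ccccc3)c(C)c3c(c2OC)OC(C)(C)CC3=O)c1C(=O)OC | intermediate
19 | 2-{[6-(benzyloxy)-8-methoxy-2,2,5-trimethyl-4-oxochroman-7-yl]oxy}-3-formyl-4-hydroxy-6-methylbenzoic acid | Cc1cc(O)c(C=O)c(Oc2c(OCc3ccccc3)c(C)c3c(c2OC)OC(C)(C)CC3=O)c1C(=O)O | intermediate
20 | 3-formyl-4-hydroxy-2-[(6-hydroxy-8-methoxy-2,2,5-trimethyl-4-oxochroman-7-yl)oxy]-6-methylbenzoic acid | Cc1cc(O)c(C=O)c(Oc2c(O)c(C)c3c(c2OC)OC(C)(C)CC3=O)c1C(=O)O | intermediate
21 | ring B methyl ether of the target: depsidone with ring C closed, ring A carrying methyl, hydroxyl and formyl, ring B carrying methyl, methoxy and the fused 2,2-dimethylpyran-4-one | Cc1cc(O)c(C=O)c2c1C(=O)Oc1c(C)c3c(c(OC)c1O2)OC(C)(C)CC3=O | intermediate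
22 | target depsidone CNP0271978.0 (21 with hydroxyl in place of the ring B methoxy group; no stereocentre) | Cc1cc(O)c(C=O)c2c1C(=O)Oc1c(C)c3c(c(O)c1O2)OC(C)(C)CC3=O | target

## Step count and least certain steps

Total: 14 steps. Longest linear sequence: 12 steps (steps 1–4, 6–8 and 10–14, from quinone 1). Steps 5 and 9 are single-step side branches.

**Step 10 (key step).** The cycloaddition is most likely to be slow. Both partners are damped push–pull systems: the diene carries an ester on its nucleophilic terminus, and the alkyne an oxygen donor on its electrophilic carbon. The reacting alkyne carbon also bears a di-ortho-substituted aryloxy group. Forcing conditions invite addition of the ketene acetal to the aldehyde carbonyl, or expulsion of the aryloxide from a zwitterionic intermediate.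

Fallback: form the aryl–oxygen bond after the ring instead of before it. The fallback sets out from 15 and 7 and comes back at 18.
- Commercial 3,3-diethoxyprop-1-yne would be brominated (NBS, AgNO3 cat., acetone) to 1-bromo-3,3-diethoxyprop-1-yne F1 and hydrolysed with aqueous acid to 3-bromoprop-2-ynal F2.
- Diene 15 should add to this small, fully activated dienophile with the same regiochemistry and give, after acid work-up, methyl 2-bromo-3-formyl-4-hydroxy-6-methylbenzoate F3.
- Protection with MOMCl and iPr2NEt gives methyl 2-bromo-3-formyl-4-(methoxymethoxy)-6-methylbenzoate F4.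
- The bromide, activated by the ortho formyl and ortho ester groups, would be displaced by the phenoxide of 7 (Cs2CO3, DMF, with CuI if the uncatalysed substitution is slow) to give methyl 2-{[6-(benzyloxy)-8-methoxy-2,2,5-trimethyl-4-oxochroman-7-yl]oxy}-3-formyl-4-(methoxymethoxy)-6-methylbenzoate F5.
- HCl in MeOH removes the methoxymethyl group and returns the route to 18.

**Step 6.** The copper-mediated C–O coupling may stall, because the phenol of 7 has two ortho substituents and its phenoxide is weakened by the para ketone. The t-BuOK elimination can also trigger enolate chemistry at the chromanone.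

Fallback: from 7, trichloroethylene and K2CO3 in DMF would give (E)-6-(benzyloxy)-7-[(1,2-dichlorovinyl)oxy]-8-methoxy-2,2,5-trimethylchroman-4-one F6. The ketone is masked in the flask as its enolate with LiN(SiMe3)2 at −78 °C. Then n-BuLi (2 equiv) converts the dichlorovinyl ether into the lithium aryloxyacetylide, which is formylated with DMF and quenched into aqueous KH2PO4. This sets out from 7 and comes back at 13, bypassing 11 and 12.

**Step 4.** Thiolate attack at the benzylic carbon (loss of the protecting group) or at the C8 methyl group may compete with the intended C7 demethylation, since the selectivity rests only on leaving-group ability.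

Fallback: differentiate the oxygens by acidity instead, from 5 and back at 7.
- BCl3 in CH2Cl2, directed by the free C6 hydroxyl, cleaves the neighbouring methoxy group and gives 6,7-dihydroxy-8-methoxy-2,2,5-trimethylchroman-4-one F7.
- The more acidic C7 hydroxyl (para to the ketone) is protected with one equivalent of MOMCl and iPr2NEt to give 6-hydroxy-8-methoxy-7-(methoxymethoxy)-2,2,5-trimethylchroman-4-one F8.
- Benzylation (BnBr, K2CO3) gives 6-(benzyloxy)-8-methoxy-7-(methoxymethoxy)-2,2,5-trimethylchroman-4-one F9.
- HCl in MeOH removes the methoxymethyl group and gives 7.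

**Step 2.** C-alkylation of the arene by the β-carbon of the protonated acid, followed by lactonization to a 4,4-dimethyldihydrocoumarin, may compete with acylation. Hydroquinones are known to take this course in plain protic acid. Air oxidation of 2 is a further loss.

Fallback: separate acylation from ring formation, from 2 and back at 5. Acylation of 2 with AcOH and BF3·OEt2 gives 1-(2,5-dihydroxy-3,4-dimethoxy-6-methylphenyl)ethan-1-one F10. Kabbe condensation with acetone and pyrrolidine then builds the 2,2-dimethylpyranone and gives 5.

## Further compounds

F1 | step 10 | 1-bromo-3,3-diethoxyprop-1-yne | CCOC(OCC)C#CBr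
F2 | step 10 | 3-bromoprop-2-ynal | O=CC#CBr
F3 | step 10 | methyl 2-bromo-3-formyl-4-hydroxy-6-methylbenzoate | COC(=O)c1c(C)cc(O)c(C=O)c1Br
F4 | step 10 | methyl 2-bromo-3-formyl-4-(methoxymethoxy)-6-methylbenzoate | COCOc1cc(C)c(C(=O)OC)c(Br)c1C=O
F5 | step 10 | methyl 2-{[6-(benzyloxy)-8-methoxy-2,2,5-trimethyl-4-oxochroman-7-yl]oxy}-3-formyl-4-(methoxymethoxy)-6-methylbenzoate | COCOc1cc(C)c(C(=O)OC)c(Oc2c(OCc3ccccc3)c(C)c3c(c2OC)OC(C)(C)CC3=O)c1C=O
F6 | step 6 | (E)-6-(benzyloxy)-7-[(1,2-dichlorovinyl)oxy]-8-methoxy-2,2,5-trimethylchroman-4-one | Cl/C=C(/Cl)Oc1c(OCc2ccccc2)c(C)c2c(c1OC)OC(C)(C)CC2=O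
F7 | step 4 | 6,7-dihydroxy-8-methoxy-2,2,5-trimethylchroman-4-one | CC1(C)CC(=O)c2c(C)c(O)c(O)c(OC)c2O1
F8 | step 4 | 6-hydroxy-8-methoxy-7-(methoxymethoxy)-2,2,5-trimethylchroman-4-one | CC1(C)CC(=O)c2c(C)c(O)c(OCOC)c(OC)c2O1
F9 | step 4 | 6-(benzyloxy)-8-methoxy-7-(methoxymethoxy)-2,2,5-trimethylchroman-4-one | CC1(C)CC(=O)c2c(C)c(OCc3ccccc3)c(OCOC)c(OC)c2O1
F10 | step 2 | 1-(2,5-dihydroxy-3,4-dimethoxy-6-methylphenyl)ethan-1-one | CC(=O)c1c(C)c(O)c(OC)c(OC)c1O
A1 | alternative 1 | 4-bromo-5,6-dimethoxy-1,8-dimethyl-9-oxo-9H-xanthen-3-yl acetate | Cc1cc(OC(C)=O)c(Br)c2oc3c(OC)c(OC)cc(C)c3c(=O)c12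
A2 | alternative 1 | depsidone from ring expansion of A1 (ring A with methyl, acetoxy and bromide; ring B with methyl and two methoxy groups) | Cc1cc(OC(C)=O)c(Br)c2c1C(=O)Oc1c(C)cc(OC)c(OC)c1O2
A3 | alternative 2 | 8-(benzyloxy)-7-hydroxy-2,2,5-trimethyl-4-oxochroman-6-yl 4-(benzyloxy)-2-fluoro-3-formyl-6-methylbenzoate | Cc1cc(OCc2ccccc2)c(C=O)c(F)c1C(=O)Oc1c(C)c2c(c(OCc3ccccc3)c1O)OC(C)(C)CC2=O
A4 | alternative 2 | bis-benzyl ether of the target | Cc1cc(OCc2ccccc2)c(C=O)c2c1C(=O)Oc1c(C)c3c(c(OCc4ccccc4)c1O2)OC(C)(C)CC3=O
A5 | alternative 3 | methyl 3-(1,3-dioxolan-2-yl)-2-({3-hydroxy-2-methoxy-4-oxo-3-[(E)-prop-1-en-1-yl]cyclobut-1-en-1-yl}oxy)-4-methoxy-6-methylbenzoate (racemic) | C/C=C/C1(O)C(OC)=C(Oc2c(C3OCCO3)c(OC)cc(C)c2C(=O)OC)C1=O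
A6 | alternative 3 | methyl 2-(3,6-dihydroxy-2-methoxy-5-methylphenoxy)-3-(1,3-dioxolan-2-yl)-4-methoxy-6-methylbenzoate | Cc1cc(O)c(OC)c(Oc2c(C3OCCO3)c(OC)cc(C)c2C(=O)OC)c1O
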